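**Retrosynthetic overview**

1. Target 19 is a C2-symmetric 2,2'-biquinone, and the last move is hydrolysis of the two quinone methyl ethers of 17. Ring A locants used below: C1 carbonyl next to C2–OH, C3–Me, C4 carbonyl, C5 inter-ring carbon, C6 aralkyl carbon; ring B the same with primes.
2. Key disconnection: C4–C5 and C4'–C5', the bond in each ring between the carbonyl carbon flanked by C–Me and the inter-ring carbon. Both are made in one operation by thermal ring expansion of bis(cyclobutenone) 14 (4π opening, then 6π closure of a dienylketene), followed by Ag2O.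
3. Enabling feature: C6=C5–C5'=C6' (the aralkyl-bearing edges of rings A and B plus the inter-ring bond) is a buta-1,3-diene whose central σ bond is the biaryl axis, and C1–C4 of each ring (O, OMe, Me, O) is a squarate-derived four-carbon unit. The hindered axis is therefore carried in as a diene bond and never made by coupling.
4. 14 comes from two-directional addition of dilithiodiene 12 (from E,E-dibromodiene 8) to two molecules of 3-methoxy-4-methylcyclobutenedione 11 (from dimethyl squarate 9). 8 comes from reductive homocoupling of bromo-iodoalkene 6, made from alkyne 5.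
5. Ring order: the two anisole rings are bought; quinone rings A and B are both formed in step 7.

Key step: step 7

Assumption: the inter-ring axis of the target carries no configurational descriptor, so no control of axial chirality is attempted, and the 2-hydroxy-1,4-quinone tautomer drawn is taken as the target.

**Route**

Step 1
Reactants: 1 1-(trimethylsilyl)propyne; 2 2-methoxybenzyl bromide
Product: 4 [4-(2-methoxyphenyl)but-1-yn-1-yl]trimethylsilane, via silylpropargyllithium 3 (not isolated)
Conditions: n-BuLi, THF, −78 → −20 °C; then 2, −78 °C → rt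
Reagents that add atoms: none
Why: Propargylic lithiation of the silyl-capped propyne followed by SN2 alkylation with the benzylic bromide should give the propargyl (not allenyl) product, the bulky silyl terminus disfavouring attack through the allenyl position; no stereocentre is formed.

Step 2
Reactants: 4 [4-(2-methoxyphenyl)but-1-yn-1-yl]trimethylsilane
Product: 5 1-(but-3-yn-1-yl)-2-methoxybenzene
Conditions: K2CO3 (cat.), MeOH, rt
Reagents that add atoms: none
Why: Methoxide-mediated protodesilylation of an alkynylsilane should free the terminal alkyne while leaving the aryl methyl ether untouched.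

Step 3
Reactants: 5 1-(but-3-yn-1-yl)-2-methoxybenzene
Product: 6 1-[(3E)-3-bromo-4-iodobut-3-en-1-yl]-2-methoxybenzene
Conditions: IBr (1.05 equiv), CH2Cl2, −78 → 0 °C, dark
Reagents that add atoms: iodine monobromide, BrI
Why: Electrophilic anti iodobromination (iodonium at the terminal carbon, Markovnikov opening by bromide at the internal carbon) should set the E geometry with Br trans to I and the aralkyl chain cis to I; low temperature and the absence of a Lewis acid should keep the anisole ring from being iodinated.

Step 4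
Reactants: 6 1-[(3E)-3-bromo-4-iodobut-3-en-1-yl]-2-methoxybenzene (two molecules)
Product: 8 (3E,5E)-3,6-dibromo-1,8-bis(2-methoxyphenyl)octa-3,5-diene, via alkenyl pinacolboronate 7 (not isolated)
Conditions: B2pin2 (0.52 equiv), PdCl2(dppf) (5 mol %), K3PO4, dioxane/H2O, 50 °C
Reagents that add atoms: none
Why: Palladium-catalysed borylative homocoupling (Miyaura borylation of half of the alkenyl iodide, then Suzuki–Miyaura coupling with the other half) should be selective because zerovalent palladium inserts into the terminal C–I bond much faster than into the hindered internal C–Br bond, and transmetalation and reductive elimination retain alkene geometry, so both bromines end up trans to the diene chain.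

Step 5
Reactants: 9 3,4-dimethoxycyclobut-3-ene-1,2-dione (dimethyl squarate)
Product: 11 3-methoxy-4-methylcyclobut-3-ene-1,2-dione, via lithium alkoxide 10 (not isolated)
Conditions: MeLi, THF, −78 °C; then (CF3CO)2O, −78 °C; aq. NH4Cl
Reagents that add atoms: methyllithium, [Li]C; water (work-up), O
Why: 1,2-Addition of MeLi to one squarate carbonyl, then trifluoroacetylation and ionisation of the tertiary alkoxide and hydrolysis of the methoxy-stabilised cation with loss of methanol, is the standard squarate-to-3-alkoxy-4-alkylcyclobutenedione transposition.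

Step 6
Reactants: 8 (3E,5E)-3,6-dibromo-1,8-bis(2-methoxyphenyl)octa-3,5-diene; 11 3-methoxy-4-methylcyclobut-3-ene-1,2-dione (two molecules)
Product: 14 4,4'-[(3E,5E)-1,8-bis(2-methoxyphenyl)octa-3,5-diene-3,6-diyl]bis(4-hydroxy-3-methoxy-2-methylcyclobut-2-en-1-one), via dilithiodiene 12 (not isolated), via dilithium bis(alkoxide) 13 (not isolated)
Conditions: t-BuLi (4.1 equiv), Et2O/THF, −78 °C; cannulate into 11 (2.4 equiv), THF, −78 °C; aq. NH4Cl
Reagents that add atoms: none
Why: Twofold bromine–lithium exchange with retention of alkene geometry, then twofold 1,2-addition of the alkenyllithium to the ketone-like carbonyl of 11 (the one next to the methoxy-bearing carbon; the other is a deactivated vinylogous ester), should give 14; because each lithium is trans to the diene chain the two carbanions cannot reach the same dione, and the two carbinol stereocentres form without control (meso/racemic mixture) and are erased in step 7.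

Step 7
Reactants: 14 4,4'-[(3E,5E)-1,8-bis(2-methoxyphenyl)octa-3,5-diene-3,6-diyl]bis(4-hydroxy-3-methoxy-2-methylcyclobut-2-en-1-one)
Product: 17 4,4'-dimethoxy-5,5'-dimethyl-2,2'-bis[2-(2-methoxyphenyl)ethyl]-[1,1'-bi(cyclohexa-1,4-diene)]-3,3',6,6'-tetrone, via bis(dienylketene) 15 (not isolated), via bis(hydroquinone) 16 (not isolated)
Conditions: PhMe (degassed), 110 °C; then Ag2O, MgSO4, rt
Reagents that add atoms: none
Why: Heating should open each 4-hydroxycyclobutenone by conrotatory 4π-electrocyclic cleavage of the C(=O)–C(OH) ring bond, the donor hydroxyl rotating outward so that the alkenyl arm turns inward and lies cis to the new ketene (drawn as 15, although the two halves need not react at the same moment). Each dienylketene should then close by thermal disrotatory 6π-electrocyclisation, the ketene carbon (the future carbonyl flanked by C–Me) bonding to the diene terminus that already carries the other half, and enolisation aromatises rings A and B to 16, which Ag2O oxidises to the bis(para-quinone). The closest known reaction type is the Moore–Liebeskind ring expansion of 4-alkenyl- and 4-aryl-4-hydroxycyclobutenones to hydroquinones and quinones, here run twice on one substrate. The transient sp3 centres at C5 and C5' vanish on aromatisation and the carbinol stereocentres of 14 vanish on ring opening, so no stereocentre needs control, and the axis is formed without control. The selectivity needed is regiochemical (carbonyl next to C–Me beside the inter-ring carbon, aralkyl carbon beside the other carbonyl) and is fixed by the site of alkenyllithium addition in step 6, while the E geometry of 14 leaves only hydrogen on the inside of each cyclising terminus and the outward hydroxyl cannot trap the ketene as a butenolide. Because the inter-ring bond is the pre-existing central σ bond of the diene, the tetra-ortho-substituted axis never has to be made by a coupling reaction.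

Step 8
Reactants: 17 4,4'-dimethoxy-5,5'-dimethyl-2,2'-bis[2-(2-methoxyphenyl)ethyl]-[1,1'-bi(cyclohexa-1,4-diene)]-3,3',6,6'-tetrone
Product: 19 4,4'-dihydroxy-5,5'-dimethyl-2,2'-bis[2-(2-methoxyphenyl)ethyl]-[1,1'-bi(cyclohexa-1,4-diene)]-3,3',6,6'-tetrone, via disodium bis(quinonolate) 18 (not isolated)
Conditions: 2 M NaOH, MeOH/THF, 0 °C → rt; then 1 M HCl
Reagents that add atoms: sodium hydroxide, [Na+].[OH-]
Why: Addition–elimination of hydroxide at the vinylogous ester carbon of each methoxyquinone (vinylogous ester saponification) should give the stabilised hydroxyquinone anion, protonated on acidification, while the two aryl methyl ethers are inert to these conditions.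

**Compound list**

1 | 1-(trimethylsilyl)propyne | CC#C[Si](C)(C)C | starting material
2 | 2-methoxybenzyl bromide | COc1ccccc1CBr | starting material
3 | [3-(trimethylsilyl)prop-2-yn-1-yl]lithium | [Li]CC#C[Si](C)(C)C | intermediate
4 | [4-(2-methoxyphenyl)but-1-yn-1-yl]trimethylsilane | COc1ccccc1CCC#C[Si](C)(C)C | intermediate
5 | 1-(but-3-yn-1-yl)-2-methoxybenzene | COc1ccccc1CCC#C | intermediate
6 | 1-[(3E)-3-bromo-4-iodobut-3-en-1-yl]-2-methoxybenzene (Br trans to I) | COc1ccccc1CC/C(Br)=C\I | intermediate
7 | 2-[(1E)-2-bromo-4-(2-methoxyphenyl)but-1-en-1-yl]-4,4,5,5-tetramethyl-1,3,2-dioxaborolane | COc1ccccc1CC/C(Br)=C\B1OC(C)(C)C(C)(C)O1 | intermediate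
8 | (3E,5E)-3,6-dibromo-1,8-bis(2-methoxyphenyl)octa-3,5-diene (each Br trans to the diene chain) | COc1ccccc1CC/C(Br)=C\C=C(\Br)CCc1ccccc1OC | intermediate
9 | 3,4-dimethoxycyclobut-3-ene-1,2-dione (dimethyl squarate) | COC1=C(OC)C(=O)C1=O | starting material
10 | lithium 2,3-dimethoxy-1-methyl-4-oxocyclobut-2-en-1-olate | COC1=C(OC)C(C)([O-])C1=O.[Li+] | intermediate
11 | 3-methoxy-4-methylcyclobut-3-ene-1,2-dione | COC1=C(C)C(=O)C1=O | intermediate
12 | (3Z,5Z)-3,6-dilithio-1,8-bis(2-methoxyphenyl)octa-3,5-diene (each Li trans to the diene chain) | COc1ccccc1CC/C([Li])=C\C=C(\[Li])CCc1ccccc1OC | intermediate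
13 | dilithium bis(alkoxide) of 14 | COc1ccccc1CC/C(C2([O-])C(OC)=C(C)C2=O)=C\C=C(\C3([O-])C(OC)=C(C)C3=O)CCc4ccccc4OC.[Li+].[Li+] | intermediate
14 | 4,4'-[(3E,5E)-1,8-bis(2-methoxyphenyl)octa-3,5-diene-3,6-diyl]bis(4-hydroxy-3-methoxy-2-methylcyclobut-2-en-1-one), mixture of meso and racemic diastereomers at the two carbinol carbons | COc1ccccc1CC/C(C2(O)C(OC)=C(C)C2=O)=C\C=C(\C3(O)C(OC)=C(C)C3=O)CCc4ccccc4OC | intermediate
15 | (3Z,5E,7E,9Z)-4,9-dihydroxy-3,10-dimethoxy-5,8-bis[2-(2-methoxyphenyl)ethyl]-2,11-dimethyldodeca-1,3,5,7,9,11-hexaene-1,12-dione | O=C=C(C)/C(OC)=C(O)\C(CCc1ccccc1OC)=C\C=C(CCc1ccccc1OC)\C(O)=C(OC)/C(C)=C=O | intermediate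
16 | 4,4'-dimethoxy-5,5'-dimethyl-2,2'-bis[2-(2-methoxyphenyl)ethyl]-[1,1'-biphenyl]-3,3',6,6'-tetrol | COc1ccccc1CCc1c(O)c(OC)c(C)c(O)c1-c1c(O)c(C)c(OC)c(O)c1CCc1ccccc1OC | intermediate
17 | 4,4'-dimethoxy-5,5'-dimethyl-2,2'-bis[2-(2-methoxyphenyl)ethyl]-[1,1'-bi(cyclohexa-1,4-diene)]-3,3',6,6'-tetrone | COc1ccccc1CCC1=C(C2=C(CCc3ccccc3OC)C(=O)C(OC)=C(C)C2=O)C(=O)C(C)=C(OC)C1=O | intermediate
18 | disodium salt of 19 (bis(quinonolate)) | COc1ccccc1CCC1=C(C2=C(CCc3ccccc3OC)C(=O)C([O-])=C(C)C2=O)C(=O)C(C)=C([O-])C1=O.[Na+].[Na+] | intermediate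
19 | 4,4'-dihydroxy-5,5'-dimethyl-2,2'-bis[2-(2-methoxyphenyl)ethyl]-[1,1'-bi(cyclohexa-1,4-diene)]-3,3',6,6'-tetrone (CNP0293637.0) | COc1ccccc1CCC1=C(C2=C(CCc3ccccc3OC)C(=O)C(O)=C(C)C2=O)C(=O)C(C)=C(O)C1=O | target

**Step count**

Total steps: 8. Longest linear sequence: 7 (steps 1, 2, 3, 4, 6, 7, 8); step 5 is a one-step side branch.

**Steps most likely to fail, with fallbacks**

Step 4 (homocoupling). What may go wrong is loss of chemoselectivity between the C–I and C–Br bonds during oxidative addition, leading to oligomers, or erosion of alkene geometry. The fallback gives up the dihalide and uses tellurium as a temporary ring. Setting out from alkyne 5, Glaser–Hay coupling (CuCl, TMEDA, O2, acetone) would give 1,8-bis(2-methoxyphenyl)octa-3,5-diyne F1. Twofold anti addition of Na2Te (from Te and NaBH4, EtOH/H2O, 60 °C) would close 2,5-bis[2-(2-methoxyphenyl)ethyl]tellurophene F2. Tellurium–lithium exchange with n-BuLi (2.1 equiv, THF, −78 °C) would open the ring to the dilithiodiene F3, in which each lithium is cis to the diene chain. Slow inverse addition of F3 to an excess of 11 at −78 °C, so that each lithium takes its own dione rather than both adding to one, would give the dilithium bis(alkoxide) F4 and, after NH4Cl, the (3Z,5Z) bis(hydroxycyclobutenone) F5. Heating F5 under the conditions of step 7 would pass through the (5Z,7Z) bis(dienylketene) F6; since alkene geometry is erased on aromatisation, the sequence comes back to the route at bis(hydroquinone) 16 and hence 17.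

Step 6 (twofold exchange and twofold addition). What may go wrong is incomplete second bromine–lithium exchange or protonation of one carbanion before it adds, leaving mono-adducts, or attack at the vinylogous ester carbonyl. The fallback builds one ring at a time with a monolithium reagent and makes the inter-ring bond afterwards by known aryl–aryl coupling. Setting out from 5, Markovnikov hydrobromination (B-bromo-9-BBN, CH2Cl2, 0 °C; AcOH) would give 2-bromoalkene F7. Exchange with t-BuLi would give alkenyllithium F8, and addition to 11 would give mono(hydroxycyclobutenone) F9. Thermolysis (PhMe, 110 °C) would give hydroquinone F10, and methylation (Me2SO4, K2CO3, acetone) the trimethoxyarene F11. Iodination (NIS, cat. CF3CO2H, MeCN) at the only free position of the electron-rich ring would give aryl iodide F12. Ullmann homocoupling (Cu powder, DMF, 150 °C) would give hexamethoxybiaryl F13, and oxidative demethylation with (NH4)2Ce(NO3)6 (MeCN/H2O, 0 °C), which leaves the anisole rings alone, comes back to the route at 17.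

Step 7 (key step). What may go wrong is diversion of a ketene by the free tertiary hydroxyl (butenolide formation), or stalling after the first ring closure so that half-rearranged material is destroyed in the oxidation. The fallback masks both hydroxyls before the rearrangement. Setting out from 14, silylation (Me3SiOTf, Et3N, CH2Cl2, −78 °C) would give bis(trimethylsilyl ether) F14. Heating (xylene, 140 °C) would give the bis(hydroquinone mono-silyl ether) F15, in which the silyl groups sit on the oxygens next to the aralkyl carbons. Oxidative desilylation with (NH4)2Ce(NO3)6 (MeCN/H2O, 0 °C) comes back to the route at 17.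

**Further compounds**

F1 | step 4 | 1,8-bis(2-methoxyphenyl)octa-3,5-diyne | COc1ccccc1CCC#CC#CCCc1ccccc1OC
F2 | step 4 | 2,5-bis[2-(2-methoxyphenyl)ethyl]tellurophene | COc1ccccc1CCC1=CC=C(CCc2ccccc2OC)[Te]1
F3 | step 4 | (3E,5E)-3,6-dilithio-1,8-bis(2-methoxyphenyl)octa-3,5-diene (each Li cis to the diene chain) | COc1ccccc1CC/C([Li])=C/C=C(\[Li])CCc1ccccc1OC
F4 | step 4 | dilithium bis(alkoxide) of F5 | COc1ccccc1CC/C(C2([O-])C(OC)=C(C)C2=O)=C/C=C(\C3([O-])C(OC)=C(C)C3=O)CCc4ccccc4OC.[Li+].[Li+]
F5 | step 4 | 4,4'-[(3Z,5Z)-1,8-bis(2-methoxyphenyl)octa-3,5-diene-3,6-diyl]bis(4-hydroxy-3-methoxy-2-methylcyclobut-2-en-1-one), diastereomer mixture at the carbinol carbons | COc1ccccc1CC/C(C2(O)C(OC)=C(C)C2=O)=C/C=C(\C3(O)C(OC)=C(C)C3=O)CCc4ccccc4OC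
F6 | step 4 | (3Z,5Z,7Z,9Z)-4,9-dihydroxy-3,10-dimethoxy-5,8-bis[2-(2-methoxyphenyl)ethyl]-2,11-dimethyldodeca-1,3,5,7,9,11-hexaene-1,12-dione | O=C=C(C)/C(OC)=C(O)\C(CCc1ccccc1OC)=C/C=C(CCc1ccccc1OC)\C(O)=C(OC)/C(C)=C=O
F7 | step 6 | 1-(3-bromobut-3-en-1-yl)-2-methoxybenzene | COc1ccccc1CCC(Br)=C
F8 | step 6 | [4-(2-methoxyphenyl)but-1-en-2-yl]lithium | [Li]C(=C)CCc1ccccc1OC
F9 | step 6 | 4-hydroxy-3-methoxy-4-[4-(2-methoxyphenyl)but-1-en-2-yl]-2-methylcyclobut-2-en-1-one (racemic) | COC1=C(C)C(=O)C1(O)C(=C)CCc1ccccc1OC
F10 | step 6 | 3-methoxy-5-[2-(2-methoxyphenyl)ethyl]-2-methylbenzene-1,4-diol | COc1ccccc1CCc1cc(O)c(C)c(OC)c1O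
F11 | step 6 | 1,3,4-trimethoxy-5-[2-(2-methoxyphenyl)ethyl]-2-methylbenzene | COc1ccccc1CCc1cc(OC)c(C)c(OC)c1OC
F12 | step 6 | 1-iodo-2,4,5-trimethoxy-6-[2-(2-methoxyphenyl)ethyl]-3-methylbenzene | COc1ccccc1CCc1c(I)c(OC)c(C)c(OC)c1OC
F13 | step 6 | 3,3',4,4',6,6'-hexamethoxy-5,5'-dimethyl-2,2'-bis[2-(2-methoxyphenyl)ethyl]-1,1'-biphenyl | COc1ccccc1CCc1c(OC)c(OC)c(C)c(OC)c1-c1c(OC)c(C)c(OC)c(OC)c1CCc1ccccc1OC
F14 | step 7 | bis(trimethylsilyl ether) of 14 (3E,5E; diastereomer mixture at the carbinol carbons) | COc1ccccc1CC/C(C2(O[Si](C)(C)C)C(OC)=C(C)C2=O)=C\C=C(\C3(O[Si](C)(C)C)C(OC)=C(C)C3=O)CCc4ccccc4OC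
F15 | step 7 | 4,4'-dimethoxy-5,5'-dimethyl-2,2'-bis[2-(2-methoxyphenyl)ethyl]-3,3'-bis(trimethylsilyloxy)-[1,1'-biphenyl]-6,6'-diol | COc1ccccc1CCc1c(O[Si](C)(C)C)c(OC)c(C)c(O)c1-c1c(O)c(C)c(OC)c(O[Si](C)(C)C)c1CCc1ccccc1OC
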